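The route disconnects the ring C4–C5 bond of the 1,2-dioxane. C3 and C6, the carbons bonded to O2 and O1, flank this bond, so each can carry a vinyl group on an acyclic peroxide in which O1–O2 already exists. Ring-closing metathesis then forms C4=C5 and the six-membered peroxide ring in one operation. The precursor is a mixed methyl peroxyketal, made by acid-catalysed addition of an (R)-allylic hydroperoxide across a 1-alkyl-1-methoxyallene; this installs the C6 vinyl group without passing through a vinyl ketone ketal. Diimide reduction, ketal equilibration, desilylation and an enyne coupling complete the synthesis.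

Key step: step 7

Ring numbering used throughout: O1, O2, C3 (bears CH2CO2Me), C4, C5, C6 (ketal carbon).
Assumption: in the peroxidase resolution (step 2) the slow-reacting enantiomer of 2 is taken to be (R), following the large/small-group preference known for this enzyme with CH2CO2Me as the large and vinyl as the small group; this is to be checked by reducing a sample to methyl 3-hydroxypent-4-enoate of known configuration.
Remark: the descriptor at C3 is (R) in 3, 11 and 12 and (S) in 13, 14, 15 and 19 only because the CIP rank of C4 against CH2CO2Me changes on saturation; the spatial arrangement is the same throughout.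

Step 1
Reactants: 1 methyl (3E)-pent-3-enoate
Product: 2 methyl (3RS)-3-hydroperoxypent-4-enoate (racemate)
Conditions: O2, hν (visible), tetraphenylporphyrin (cat.), CH2Cl2, 0 °C; chromatography
Reagents that add atoms: dioxygen, O=O
Why: Schenck ene reaction of singlet oxygen, in which C–O bond formation at C3 with transfer of a C5 hydrogen moves the double bond to C4=C5 and gives the racemic allylic hydroperoxide; the competing ene mode that removes a C2 hydrogen gives the conjugated 4-hydroperoxy-2-enoate, which may well be the larger share and is removed by chromatography.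

Step 2
Reactants: 2 methyl (3RS)-3-hydroperoxypent-4-enoate
Product: 3 methyl (3R)-3-hydroperoxypent-4-enoate
Conditions: horseradish peroxidase, guaiacol, phosphate buffer pH 6, rt, run to just past half conversion; chromatography
Reagents that add atoms: none
Why: Enzymatic kinetic resolution by peroxidase-catalysed enantioselective reduction of a racemic secondary hydroperoxide, in which the (S)-enantiomer should be reduced to the alcohol and the (R)-hydroperoxide left untouched, so that the later ring stereocentre C3 is fixed here without any bond to it being made or broken.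

Step 3
Reactants: 4 5-chloropent-1-yne
Product: 6 (5-chloropent-1-yn-1-yl)tri(propan-2-yl)silane, via (5-chloropent-1-yn-1-yl)lithium 5 (not isolated)
Conditions: n-BuLi, THF, −78 °C; then iPr3SiCl, −78 °C → rt
Reagents that add atoms: chlorotri(propan-2-yl)silane, CC(C)[Si](Cl)(C(C)C)C(C)C
Why: Deprotonation of the terminal alkyne and C-silylation of the lithium acetylide, which at low temperature is much faster than any attack on the primary chloride.

Step 4
Reactants: 6 (5-chloropent-1-yn-1-yl)tri(propan-2-yl)silane
Product: 7 (5-iodopent-1-yn-1-yl)tri(propan-2-yl)silane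
Conditions: NaI, acetone, reflux
Reagents that add atoms: sodium iodide, [Na+].[I-]
Why: Finkelstein halide exchange, driven by precipitation of sodium chloride from acetone, provides the more reactive primary iodide for the alkylation that follows.

Step 5
Reactants: 8 methoxyallene (1-methoxypropa-1,2-diene); 7 (5-iodopent-1-yn-1-yl)tri(propan-2-yl)silane
Product: 10 (6-methoxyocta-6,7-dien-1-yn-1-yl)tri(propan-2-yl)silane, via (1-methoxypropa-1,2-dien-1-yl)lithium 9 (not isolated)
Conditions: 8 (slight excess), n-BuLi, THF, −40 °C; then 7, −40 °C → rt; chromatography on Et3N-deactivated silica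
Reagents that add atoms: none
Why: α-Lithiation of the alkoxyallene at C1 followed by SN2 alkylation with the primary iodide, the standard use of lithiated methoxyallene, should give the 1-alkyl-1-methoxyallene while the hindered silylalkyne stays inert.

Step 6
Reactants: 3 methyl (3R)-3-hydroperoxypent-4-enoate; 10 (6-methoxyocta-6,7-dien-1-yn-1-yl)tri(propan-2-yl)silane
Product: 11 methyl (3R)-3-[(3-methoxy-8-[tri(propan-2-yl)silyl]oct-1-en-7-yn-3-yl)peroxy]pent-4-enoate (both epimers at the ketal carbon)
Conditions: 10 (1.3 equiv), PPTS (cat.), CH2Cl2, 0 °C; Et3N quench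
Reagents that add atoms: none
Why: Acid-catalysed addition of a hydroperoxide to an enol ether (perketalisation), applied to the oxygen-substituted double bond of an alkoxyallene: protonation at the central allene carbon gives an oxocarbenium ion whose new vinyl group starts orthogonal to the empty orbital, so the hydroperoxide should attack the ketal carbon and not the allylic terminus; C3 is untouched and the ketal carbon forms as both epimers.

Step 7
Reactants: 11 methyl (3R)-3-[(3-methoxy-8-[tri(propan-2-yl)silyl]oct-1-en-7-yn-3-yl)peroxy]pent-4-enoate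
Product: 12 methyl 2-[(3R,6RS)-6-methoxy-6-{5-[tri(propan-2-yl)silyl]pent-4-yn-1-yl}-3,6-dihydro-1,2-dioxin-3-yl]acetate (C6 epimer mixture)
Conditions: second-generation Hoveyda–Grubbs catalyst (5–10 mol%), CH2Cl2 (5 mM), 40 °C, argon sparge
Reagents that add atoms: none
Why: Proposed new method: the ruthenium alkylidene should load onto the less hindered C3 vinyl group, add to the C6 vinyl group in a [2+2] step and open the ruthenacyclobutane by retro-[2+2], which forms the C4=C5 bond and releases ethene while the O1–O2 bond stays a spectator. The closest known reaction types are ring-closing metathesis of bis-allylic ethers and mixed allylic acetals to six-membered oxygen heterocycles, and ruthenium-catalysed cross-metathesis of alkenes that carry dialkyl peroxides. The 3,6-dihydro-1,2-dioxin ring closes as a six-membered ring with an endocyclic alkene that can only be cis, and the gauche C–O–O–C geometry of the peroxide holds the two vinyl groups within reach. No stereocentre is created: C3 comes unchanged from 3, and C6, present as both epimers, is corrected in step 9. The step needs alkene–alkene metathesis to win over enyne metathesis and oligomerisation, which the bulky triisopropylsilyl cap on the internal alkyne, the favourable ring size and high dilution should secure; a phosphine-free catalyst is chosen so that no free phosphine can reduce the peroxide.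

Step 8
Reactants: 12 methyl 2-[(3R,6RS)-6-methoxy-6-{5-[tri(propan-2-yl)silyl]pent-4-yn-1-yl}-3,6-dihydro-1,2-dioxin-3-yl]acetate
Product: 13 methyl 2-[(3S,6RS)-6-methoxy-6-{5-[tri(propan-2-yl)silyl]pent-4-yn-1-yl}-1,2-dioxan-3-yl]acetate (C6 epimer mixture)
Conditions: KO2CN=NCO2K (excess), AcOH, CH2Cl2, 0 °C → rt
Reagents that add atoms: none
Why: Diimide reduction, a concerted syn transfer of two hydrogens that leaves O–O bonds intact and is established for unsaturated cyclic peroxides, should saturate the cis ring alkene in preference to the sterically shielded silylalkyne.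

Step 9
Reactants: 13 methyl 2-[(3S,6RS)-6-methoxy-6-{5-[tri(propan-2-yl)silyl]pent-4-yn-1-yl}-1,2-dioxan-3-yl]acetate
Product: 14 methyl 2-[(3S,6R)-6-methoxy-6-{5-[tri(propan-2-yl)silyl]pent-4-yn-1-yl}-1,2-dioxan-3-yl]acetate
Conditions: camphorsulfonic acid (cat.), MeOH, rt; chromatography, minor epimer resubmitted
Reagents that add atoms: methanol, CO
Why: Acid-catalysed ketal exchange through the cyclic peroxycarbenium ion equilibrates C6 under thermodynamic control, and the anomeric effect should favour the epimer with axial OMe and both carbon substituents equatorial, that is OMe cis to CH2CO2Me as in the target.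

Step 10
Reactants: 14 methyl 2-[(3S,6R)-6-methoxy-6-{5-[tri(propan-2-yl)silyl]pent-4-yn-1-yl}-1,2-dioxan-3-yl]acetate
Product: 15 methyl 2-[(3S,6R)-6-methoxy-6-(pent-4-yn-1-yl)-1,2-dioxan-3-yl]acetate
Conditions: Bu4NF, AcOH (1:1), THF, 0 °C → rt
Reagents that add atoms: none
Why: Fluoride-induced protodesilylation of the alkynylsilane, buffered with acetic acid so that the β-peroxy ester does not meet a base strong enough for retro-oxa-Michael opening of the ring.

Step 11
Reactants: 16 dec-9-en-1-ol
Product: 17 dec-9-enal
Conditions: TEMPO (cat.), PhI(OAc)2, CH2Cl2, rt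
Reagents that add atoms: none
Why: Nitroxyl-catalysed oxidation of the primary alcohol with a hypervalent iodine co-oxidant stops at the aldehyde and does not touch the terminal alkene.

Step 12
Reactants: 17 dec-9-enal
Product: 18 (1E)-1-iodoundeca-1,10-diene
Conditions: CrCl2, CHI3, THF, 0 °C → rt
Reagents that add atoms: iodoform, IC(I)I
Why: Takai olefination, in which the geminal dichromium species formed from iodoform adds to the aldehyde and eliminates with the alkyl group and iodine anti, should give the (E)-vinyl iodide and leave the remote terminal alkene alone.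

Step 13
Reactants: 15 methyl 2-[(3S,6R)-6-methoxy-6-(pent-4-yn-1-yl)-1,2-dioxan-3-yl]acetate; 18 (1E)-1-iodoundeca-1,10-diene
Product: 19 methyl 2-{(3S,6R)-6-[(6E)-hexadeca-6,15-dien-4-yn-1-yl]-6-methoxy-1,2-dioxan-3-yl}acetate
Conditions: PdCl2(PPh3)2 (cat.), CuI (cat.), Et3N, THF, rt, degassed
Reagents that add atoms: none
Why: Sonogashira coupling of the terminal alkyne with the vinyl iodide proceeds with retention of the (E) geometry under mild Pd/Cu/amine conditions that monocyclic 1,2-dioxanes tolerate, and joins the side chain without touching C3 or C6.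

Compound list
1 | methyl (3E)-pent-3-enoate | C/C=C/CC(=O)OC | starting material
2 | methyl (3RS)-3-hydroperoxypent-4-enoate (racemate) | C=CC(CC(=O)OC)OO | intermediate
3 | methyl (3R)-3-hydroperoxypent-4-enoate | OO[C@@H](C=C)CC(=O)OC | intermediate
4 | 5-chloropent-1-yne | C#CCCCCl | starting material
5 | (5-chloropent-1-yn-1-yl)lithium | [Li]C#CCCCCl | intermediate (not isolated)
6 | (5-chloropent-1-yn-1-yl)tri(propan-2-yl)silane | ClCCCC#C[Si](C(C)C)(C(C)C)C(C)C | intermediate
7 | (5-iodopent-1-yn-1-yl)tri(propan-2-yl)silane | ICCCC#C[Si](C(C)C)(C(C)C)C(C)C | intermediate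
8 | methoxyallene (1-methoxypropa-1,2-diene) | COC=C=C | starting material
9 | (1-methoxypropa-1,2-dien-1-yl)lithium | [Li]C(OC)=C=C | intermediate (not isolated)
10 | (6-methoxyocta-6,7-dien-1-yn-1-yl)tri(propan-2-yl)silane | C=C=C(OC)CCCC#C[Si](C(C)C)(C(C)C)C(C)C | intermediate
11 | methyl (3R)-3-[(3-methoxy-8-[tri(propan-2-yl)silyl]oct-1-en-7-yn-3-yl)peroxy]pent-4-enoate (both epimers at the ketal carbon) | CC(C)[Si](C(C)C)(C(C)C)C#CCCCC(OC)(C=C)OO[C@@H](C=C)CC(=O)OC | intermediate
12 | methyl 2-[(3R,6RS)-6-methoxy-6-{5-[tri(propan-2-yl)silyl]pent-4-yn-1-yl}-3,6-dihydro-1,2-dioxin-3-yl]acetate (C6 epimer mixture; the (6R) epimer is drawn) | CC(C)[Si](C(C)C)(C(C)C)C#CCCC[C@]1(OC)C=C[C@@H](CC(=O)OC)OO1 | intermediate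
13 | methyl 2-[(3S,6RS)-6-methoxy-6-{5-[tri(propan-2-yl)silyl]pent-4-yn-1-yl}-1,2-dioxan-3-yl]acetate (C6 epimer mixture) | CC(C)[Si](C(C)C)(C(C)C)C#CCCCC1(OC)CC[C@@H](CC(=O)OC)OO1 | intermediate
14 | methyl 2-[(3S,6R)-6-methoxy-6-{5-[tri(propan-2-yl)silyl]pent-4-yn-1-yl}-1,2-dioxan-3-yl]acetate | CC(C)[Si](C(C)C)(C(C)C)C#CCCC[C@]1(OC)CC[C@@H](CC(=O)OC)OO1 | intermediate
15 | methyl 2-[(3S,6R)-6-methoxy-6-(pent-4-yn-1-yl)-1,2-dioxan-3-yl]acetate | C#CCCC[C@]1(OC)CC[C@@H](CC(=O)OC)OO1 | intermediate
16 | dec-9-en-1-ol | C=CCCCCCCCCO | starting material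
17 | dec-9-enal | C=CCCCCCCCC=O | intermediate
18 | (1E)-1-iodoundeca-1,10-diene | C=CCCCCCCC/C=C/I | intermediate
19 | methyl 2-{(3S,6R)-6-[(6E)-hexadeca-6,15-dien-4-yn-1-yl]-6-methoxy-1,2-dioxan-3-yl}acetate | C=CCCCCCCC/C=C/C#CCCC[C@]1(OC)CC[C@@H](CC(=O)OC)OO1 | target

Total step count: 13
Longest linear sequence: 9 steps (steps 3, 4, 5, 6, 7, 8, 9, 10, 13)

Steps most likely to fail

Step 7 (ring-closing metathesis). The ruthenium carbene may be destroyed by the allylic O–O bond, or the C3-bound alkylidene may fail to engage the hindered vinyl group on the fully substituted ketal carbon, so that the C3 vinyl groups dimerise. The fallback uses known chemistry, avoids metathesis and closes the ring by C–O bond formation; it sets out from 3 and 6 and comes back at 14.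
- Hydroperoxide 3 is capped with 2-methoxypropene (PPTS) as methyl (3R)-3-[(2-methoxypropan-2-yl)peroxy]pent-4-enoate F1.
- Ozonolysis of F1 with dimethyl sulfide work-up gives the peroxy aldehyde methyl (3R)-3-[(2-methoxypropan-2-yl)peroxy]-4-oxobutanoate F2.
- In parallel the Grignard reagent from chloride 6 is acylated with 2-chloro-N-methoxy-N-methylacetamide to 1-chloro-7-[tri(propan-2-yl)silyl]hept-6-yn-2-one F3.
- F3 with triphenylphosphine and then aqueous sodium carbonate gives the stabilised ylide 1-(triphenyl-λ5-phosphanylidene)-7-[tri(propan-2-yl)silyl]hept-6-yn-2-one F4.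
- Wittig reaction of F2 with F4 under neutral conditions gives the enone methyl (3R,4E)-3-[(2-methoxypropan-2-yl)peroxy]-6-oxo-11-[tri(propan-2-yl)silyl]undec-4-en-10-ynoate F5.
- Diimide saturates the enone alkene to methyl (3S)-3-[(2-methoxypropan-2-yl)peroxy]-6-oxo-11-[tri(propan-2-yl)silyl]undec-10-ynoate F6.
- Camphorsulfonic acid in methanol removes the perketal, closes the hydroperoxy ketone to the six-membered peroxyhemiketal and converts it into the thermodynamic methyl ketal 14.

Step 2 (enzymatic resolution). The enzyme may discriminate poorly between the enantiomers of this small substrate, or may consume the wanted (R)-enantiomer. The fallback is a chromatographic resolution through diastereomeric perketals; it sets out from 2 and comes back at 3.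
- Racemic 2 is added (PPTS, CH2Cl2) to the enantiopure enol ether (1R,2S)-2-phenylcyclohexyl prop-1-en-2-yl ether F7, made from commercial (1R,2S)-2-phenylcyclohexan-1-ol and 2-methoxypropene.
- The two diastereomeric perketals are separated by chromatography; the one wanted is methyl (3R)-3-({2-[(1R,2S)-2-phenylcyclohexyl]oxypropan-2-yl}peroxy)pent-4-enoate F8, assigned by reducing a sample to the known alcohol.
- Aqueous acetic acid in THF releases 3.

Step 6 (hydroperoxide addition to the allene). The oxocarbenium ion may be captured at its allylic terminus, or the allene may hydrate and oligomerise under acid before the hydroperoxide adds. The fallback replaces the kinetic addition by an equilibrium exchange on an isolable ketal; it sets out from 10 (with 3) and comes back at 11.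
- Allene 10 is first converted with methanol and PPTS into the dimethyl ketal (6,6-dimethoxyoct-7-en-1-yn-1-yl)tri(propan-2-yl)silane F9.
- Transketalisation of F9 with 3 (PPTS, CH2Cl2, 5 Å molecular sieves to take up methanol) gives 11.

Further compounds
F1 | step 7 | methyl (3R)-3-[(2-methoxypropan-2-yl)peroxy]pent-4-enoate | COC(C)(C)OO[C@@H](C=C)CC(=O)OC
F2 | step 7 | methyl (3R)-3-[(2-methoxypropan-2-yl)peroxy]-4-oxobutanoate | COC(C)(C)OO[C@@H](C=O)CC(=O)OC
F3 | step 7 | 1-chloro-7-[tri(propan-2-yl)silyl]hept-6-yn-2-one | CC(C)[Si](C(C)C)(C(C)C)C#CCCCC(=O)CCl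
F4 | step 7 | 1-(triphenyl-λ5-phosphanylidene)-7-[tri(propan-2-yl)silyl]hept-6-yn-2-one | CC(C)[Si](C(C)C)(C(C)C)C#CCCCC(=O)C=P(c1ccccc1)(c1ccccc1)c1ccccc1
F5 | step 7 | methyl (3R,4E)-3-[(2-methoxypropan-2-yl)peroxy]-6-oxo-11-[tri(propan-2-yl)silyl]undec-4-en-10-ynoate | COC(C)(C)OO[C@@H](/C=C/C(=O)CCCC#C[Si](C(C)C)(C(C)C)C(C)C)CC(=O)OC
F6 | step 7 | methyl (3S)-3-[(2-methoxypropan-2-yl)peroxy]-6-oxo-11-[tri(propan-2-yl)silyl]undec-10-ynoate | COC(C)(C)OO[C@@H](CCC(=O)CCCC#C[Si](C(C)C)(C(C)C)C(C)C)CC(=O)OC
F7 | step 2 | (1R,2S)-2-phenylcyclohexyl prop-1-en-2-yl ether | CC(=C)O[C@@H]1CCCC[C@H]1c1ccccc1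
F8 | step 2 | methyl (3R)-3-({2-[(1R,2S)-2-phenylcyclohexyl]oxypropan-2-yl}peroxy)pent-4-enoate | CC(C)(O[C@@H]1CCCC[C@H]1c1ccccc1)OO[C@@H](C=C)CC(=O)OC
F9 | step 6 | (6,6-dimethoxyoct-7-en-1-yn-1-yl)tri(propan-2-yl)silane | C=CC(OC)(OC)CCCC#C[Si](C(C)C)(C(C)C)C(C)C
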